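The runs are simulated on assumed constants.

A small charge of L, 0.20 M, sits over 0.260 M of Z, all of it solid at the start, and if one Z serves one L, then L is the limiting reagent.

| flask | L | Z | remark | time |
|---|---|---|---|---|
| spring | 0.20 M | 0.26 M | the very flask that is asked about, followed so far |  |
| winter | 0.40 M | 0.26 M | run made earlier |  |
| flask | 0.20 M | 0.260 M |  | 8.0 h |

spring run (percent of the L charged)

| time / min | Q / % | L / % |
|---|---|---|
| 8.00 | 2 | 99 |
| 12.0 | 2 | 99 |
| 20.0 | 5 | 96 |
| 40.0 | 8 | 94 |
| 60.0 | 12 | 91 |
| 90.0 | 17 | 83 |

winter run (percent of the L charged)

| time / h | Q / % | L / % |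
|---|---|---|
| 0.667 | 5 | 93 |
| 1.00 | 10 | 91 |
| 2.00 | 19 | 81 |
| 3.00 | 28 | 72 |
| 5.00 | 44 | 55 |
| 8.00 | 61 | 39 |

(standard deviation of a reading: 1.5 percentage points)

- as a solid, counted per litre of solution: Z
- at the start none of Z is in solution

1. how much Q there is at 8.0 h, in percent of the L charged
2. the change that raises the amount of Q at 8.0 h, in percent of the L charged most ("none" if none brings more than 2 percentage points) (Tuesday's / Monday's / none)
3. amount of Q at 8.0 h, in percent of the L charged, after Monday's

- Tuesday's: doubling the solubility of Z, all else as stated
- Monday's: doubling the dissolution coefficient of Z, all else as stated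

I keep the books on L. At the last winter reading, 39% is left as L and 61% stands as Q, which makes 100%, so the ledger needs these two entries. Now take the dissolving as the fast step and treat it as settled: dissolved Z then holds a steady level, and c_L decays as a pseudo-first-order lag. Its measure is the time constant of L, the time divided by minus the logarithm of the fraction of L left, read while Z is still in hand: 8.36 h at the winter reading of 5.00 h, where one Z per L leaves 0.0840 M of Z, solid and dissolved together. I pass over the last winter reading, since the same count leaves 0.0160 M of Z there, and the level may have fallen by then. The spring run, with half the L, reads 8.05 h at its last point, with readings scattered by 1.5 percentage points.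

For the flask at 8.0 h, the entry for Q is therefore 61.6%. That draws 0.123 M of Z and leaves 0.137 M of Z, solid and dissolved together, so the books close with Z still in hand. Monday's change, doubling the dissolution coefficient of Z, speeds a step I take as settled, so I expect about the same figure. Tuesday's, doubling the solubility of Z, lifts the level itself, so I choose Tuesday's.

The forecast, slightly higher, gives 63%, Tuesday's and 66%: “Percentage rate is therefore nearly independent of L”.

The flask gives 62.3%. Tuesday's adds 12 points, and Monday's adds 0.57 points, reaching 62.9%, so the best change is Tuesday's.

    Z ⇌ D, rate k1*(cs1 - [D]) while solid is left; crystals form when [D] > cs1 (solubility = 0.0750 M, k = 5.94 /h)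
    L + D → Q, rate k2*[L]*[D]^0.5 (k = 0.459 /M^0.5/h)

By 8.0 h, the dissolving of Z could deliver 1782% of the L charged into a solution kept empty, if the solid never ran out, far more than the 62.3% turned over by the making of Q in this flask. Dissolved D stands at 0.0706 M after 0.800 h and 0.0734 M at 8.00 h, slightly below the solubility of 0.075 M. The half-life of L at 8.00 h, 5.6 h, corresponds to a time constant of 8.08 h, against the 8.36 h I carried. For the same flask read at 20 h, 8.36 h gives 90.9% Q, and that flask holds 91.6%, with 0.845% of its Z charge still solid.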